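## Analysis of the target

The target 22 is a triflavanoid made of three flavan-3-ol units, called here U (upper), M (middle) and L (lower); each has a phloroglucinol ring A, a dihydropyran ring C and a catechol ring B. C4 of U is bonded to C8 of M (a 4β→8 carbon–carbon interflavan bond), and C4 of M is joined to C4 of L through one ether oxygen. There are nine stereocentres. U is (2R,3R,4R) and M is (2R,3R,4S), both 2,3-cis-3,4-trans units of the (−)-epicatechin series with β substituents at C4. L is (2S,3S,4S): it belongs to the enantiomeric 2S series and carries its aryl group, its C3 hydroxyl and the C4 ether oxygen on one face of ring C. The molecule has twelve phenolic and three secondary hydroxyl groups, and its central C4(M)–O–C4(L) ether is benzylic on both sides to electron-rich phloroglucinol rings, so it ionises with acid, is open to hydrogenolysis and can fragment through quinone methides once the ring A phenols are free. The ether is the hard part: it links two hindered secondary benzylic carbons, capture of a C4 cation of L by an alcohol would give the 3,4-trans and not the required 3,4-cis arrangement, and unit L cannot be taken from the chiral pool because C2 and C3 are opposite to those of 1. The strategy rests on the fact that C4 of L is bonded only to the ether oxygen, to C4a of ring A of L, to C3 of L and to hydrogen. It can therefore be traced back to the carbonyl carbon of a benzoate ester of the 4β-hydroxyl of M, so that the inter-unit C–O bond is made by acylation and ring C of L is closed afterwards by forming C3=C4 from that carbonyl and a terminal alkene.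

## Retrosynthetic reasoning

**22 ⇒ 21.** The twelve phenols and the C3 hydroxyls of U and M are carried as benzyl ethers and released last; the C3 hydroxyl of L is already free in 21. Benzyl is chosen because it survives every reagent of the route, cannot migrate to a neighbouring alkoxide, and leaves under neutral conditions, the only ones the central ether tolerates. The forward step must cleave fourteen O–CH2Ph bonds without touching the two C4–O bonds.

**21 ⇒ 20 ⇒ 19 ⇒ 17.** In ring C of L the C3–O and C4–H bonds are removed, which leads back to the cyclic enol ether 17. An anti hydration with oxygen on the face of the aryl group is not available. The forward route therefore adds hydrogen to C4 and oxygen to C3 on the face away from the C2 aryl group (19, which fixes C4), and then inverts C3 alone through ketone 20 and hydride delivery from the open face (21). Two of the three stereocentres of L thus follow from the third, C2.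

**17 ⇒ 16 (key disconnection).** The C3=C4 bond of 17 is cut into an ester carbonyl (C4) and a terminal alkene (C3), giving ester 16, a di-ortho-oxygenated benzoate whose ortho oxygen carries a 1-arylallyl group. Cutting here turns the hindered secondary–secondary ether into an ester, the easiest C–O bond to make between two hindered partners, and the ring closure needs neither a leaving group nor a cation at a benzylic carbon. The forward reaction is a carbonyl–alkene metathesis by a titanium alkylidene; it must join the carbonyl carbon to the internal alkene carbon and leave C2 alone.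

**16 ⇒ 6 + 14 (through 15).** The acyl C–O bond is cut into the dimer alcohol 6 and acid 14. The forward step uses the sodium alkoxide of 6 and acid chloride 15; a di-ortho-alkoxybenzoyl chloride reacts through an acylium-like transition state that tolerates hindrance. A mixed-anhydride method is avoided because both carbonyls of such an anhydride would be di-ortho-substituted.

**14 ⇒ 13 ⇒ 12 + 10.** The carboxyl group is carried as the aldehyde 13. An alkyl benzoate at this position would be di-ortho-substituted and could only be hydrolysed with forcing base and heat, which the allylic, benzylic C–H of the ether would not survive, whereas chlorite oxidation of an aldehyde is mild. The O–C2 bond of L is then cut into phenol 12 and cinnamyl carbonate 10; iridium-catalysed branched allylic etherification forms it and sets C2 of L under ligand control.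

**12 ⇒ 11; 10 ⇒ 9 ⇒ 8 ⇒ 7.** Phenol 12 comes from 11 by benzylation of the two non-chelated hydroxyls. Carbonate 10 comes from 7 by two-carbon olefination (8), reduction (9) and carbonate formation.

**6 ⇒ 5 ⇒ 4 + 3 ⇒ 2 ⇒ 1.** The 4β-hydroxyl of M is removed to give 5 (benzylic oxidation in the forward sense). The C4(U)–C8(M) bond is cut into the C4-activated monomer 4 and the nucleophile 3, both made from 1 through 2. C2 and C3 of U and M come from 1; both C4 centres are set trans to the resident C3 benzyloxy group.

## Alternatives that were turned down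

**Alternative 1:** Ring A of unit M is taken apart at C8a–C4a and C5–C6 and rebuilt by a Danheiser-type benzannulation. Cyclobutenone A2, carrying unit U on its sp3 carbon, is heated with siloxyalkyne A3, carrying the future C4–C3–C2 chain of M. Four-electron opening of A2 to a vinylketene, [2+2] addition to A3, a second four-electron opening and a six-electron closure give the phenol A1, whose free hydroxyl is the future O1 of M.
- For: the U–M connectivity is fixed by construction (no 4→6 isomer, no excess nucleophile, no oligomers), and the C5 and C7 oxygens of M come out differentiated.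
- Against: the ring it builds is one that 1 supplies ready-made. A2 needs a C4(U)–C(sp3) bond that must itself come from C4 cation chemistry, and A3 needs two stereocentres that are free in 1. After A1 the pyran ring of M must still be closed by displacement at a benzylic carbon bearing an electron-rich aryl group (inversion needed, ionisation threatens it), the C5 silyl ether exchanged, and C4 of M oxidised as in step 5.
- Comparison: none of this reaches the C4–O–C4 ether or unit L, so the second half of the chosen route would still be needed after a much longer first half. On regiochemical certainty of the U–M bond this alternative is the stronger; the chosen strategy accepts the preference of 3 for reaction at C8 and spends its key step on the bond unique to 22.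

**Alternative 2:** Ring C of unit U is disconnected at C3–C4 and O1–C2. The diaryl carbinol A5 is ionised to its ortho-quinone methide, the α-benzyloxy enamine A6 attacks the methide carbon, and the phenol oxygen closes onto the iminium carbon; hydrolysis gives lactol A4.
- For: a convergent [4+2] assembly; the C4(U)–C8(M) bond exists before the ring is made (by carbonyl addition of a C8-metallated flavan), so its position is certain; a 3,4-trans outcome is expected.
- Against: all three stereocentres of U must be created. C3 and C4 form under the weak influence of the remote stereocentres of M or of a chiral amine. C2 follows by aryl addition to the oxocarbenium ion of A4, where attack anti to the C3 substituent favours 2,3-trans and not the required 2,3-cis. 1 supplies C2 and C3 of U at no cost.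
- Comparison: longer, weaker in stereocontrol, and again silent on the ether and on L. Its only advantage is that it avoids the excess of 3 used in step 4.

**Alternative 3:** Ring C of unit M is disconnected at C4a–C4 and O1–C2. The bromomagnesium phenoxide of hub A8 adds through its one free ortho carbon to the aldehyde of cis-epoxy aldehyde A9, and the phenoxide then opens the epoxide at the benzylic carbon with inversion, giving flavan-3,4-diol A7 as C4 epimers.
- For: the U–M connectivity is unambiguous, and M arrives already oxygenated at C4, so the oxidation of a dimer (step 5) is not needed. On these two points it is as strong as or stronger than the chosen route.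
- Against: C4 is uncontrolled, and the free C3 and C4 hydroxyls of A7 must be told apart before acylation. A9 is prone to epimerisation and ionisation. The closure must be 6-endo at the benzylic carbon with clean inversion, while 5-exo opening and SN1 leakage at C2 compete. A8 itself needs a Lewis-acid arylation of 4 and selective unmasking of one phenol.
- Comparison: the ether and L are not addressed, so steps 9–17 would follow unchanged. The chosen strategy takes every stereocentre of U and M from 1 or sets it trans to a resident C3 substituent, and concentrates the uncertain chemistry in the one step that builds the part of 22 for which no building block exists.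

Key step: step 13

**Remarks on the chemistry**
- Assumption: in step 10 the (Ra,Rc,Rc) ligand is taken to give the (R)-ether 13; if the sense of induction is the opposite, the (Sa,Sc,Sc) ligand is used and nothing else changes.
- Flavan numbering is used for all intermediates. β is the face opposite to the C2 aryl groups of U and M. "Dimer-4β-yl" is 6 without its hydroxyl group; "dimer-4β-yloxy" is 6 without its hydroxyl hydrogen.

## Route

Step 1
Reactants: 1 (−)-epicatechin
Product: 2 5,7,3′,4′-tetra-O-benzyl-(−)-epicatechin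
Conditions: BnBr (4.4 equiv), K2CO3, DMF, 0 °C → rt
Reagents that add atoms: benzyl bromide, BrCc1ccccc1
Why: Williamson etherification of the four phenols; the weak base leaves the secondary C3 hydroxyl alone and keeps C-benzylation of ring A low.

Step 2
Reactants: 2 5,7,3′,4′-tetra-O-benzyl-(−)-epicatechin
Product: 3 3,5,7,3′,4′-penta-O-benzyl-(−)-epicatechin
Conditions: NaH, BnBr, Bu4NI (cat.), DMF, 0 °C → rt
Reagents that add atoms: benzyl bromide, BrCc1ccccc1
Why: Williamson etherification of the axial C3 alkoxide; no stereocentre is touched.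

Step 3
Reactants: 3 3,5,7,3′,4′-penta-O-benzyl-(−)-epicatechin
Product: 4 (2R,3R,4S)-4-(2-ethoxyethoxy)-3,5,7,3′,4′-penta-O-benzylepicatechin (4β ether)
Conditions: DDQ (2 equiv), 2-ethoxyethanol, CH2Cl2, rt
Reagents that add atoms: 2-ethoxyethanol, CCOCCO
Why: Benzylic oxidation by hydride abstraction from C4, whose cation is stabilised by the 5,7-dialkoxy ring A; the alcohol adds anti to the quasi-axial C3 benzyloxy group, giving the 4β (3,4-trans) ether.

Step 4
Reactants: 4 (2R,3R,4S)-4-(2-ethoxyethoxy)-penta-O-benzylepicatechin; 3 penta-O-benzyl-(−)-epicatechin (4 equiv, excess recovered)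
Product: 5 deca-O-benzyl epicatechin-(4β→8)-epicatechin, C4 of U (R)
Conditions: TMSOTf (cat.), CH2Cl2, −78 °C
Reagents that add atoms: none
Why: Lewis-acid-promoted Friedel–Crafts alkylation: the C4 cation of 4 is attacked by C8 of 3 (more accessible and more nucleophilic than C6, which lies between two benzyloxy groups) from the face anti to the C3 benzyloxy group, so the new centre is 4β; the excess of 3 suppresses oligomers and the minor 4→6 isomer is removed by chromatography.

Step 5
Reactants: 5 deca-O-benzyl epicatechin-(4β→8)-epicatechin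
Product: 6 deca-O-benzyl epicatechin-(4β→8)-epicatechin-4β-ol, C4 of M (S)
Conditions: DDQ (1.3 equiv), CH2Cl2–H2O (18:1), 0 °C → rt
Reagents that add atoms: water, O
Why: The same benzylic oxidation, now at the only CH2 group of 5; the quasi-axial C4–H of M is aligned with ring A, whereas the remaining C4–H of U is quasi-equatorial and shielded, and water adds anti to the C3 benzyloxy group to give the 4β-alcohol.

Step 6
Reactants: 7 3,4-bis(benzyloxy)benzaldehyde
Product: 8 ethyl (E)-3-[3,4-bis(benzyloxy)phenyl]prop-2-enoate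
Conditions: (EtO)2P(O)CH2CO2Et, NaH, THF, 0 °C → rt
Reagents that add atoms: triethyl phosphonoacetate, CCOC(=O)CP(=O)(OCC)OCC
Why: Horner–Wadsworth–Emmons olefination, E-selective with a stabilised phosphonate.

Step 7
Reactants: 8 ethyl (E)-3-[3,4-bis(benzyloxy)phenyl]prop-2-enoate
Product: 9 (E)-3-[3,4-bis(benzyloxy)phenyl]prop-2-en-1-ol
Conditions: i-Bu2AlH (2.2 equiv), CH2Cl2, −78 °C; aq. KNaC4H4O6
Reagents that add atoms: none
Why: 1,2-Reduction of the unsaturated ester to the allylic alcohol; the alkene geometry is kept.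

Step 8
Reactants: 9 (E)-3-[3,4-bis(benzyloxy)phenyl]prop-2-en-1-ol
Product: 10 (E)-3-[3,4-bis(benzyloxy)phenyl]prop-2-en-1-yl methyl carbonate
Conditions: ClCO2Me, pyridine, CH2Cl2, 0 °C
Reagents that add atoms: methyl chloroformate, COC(=O)Cl
Why: Acylation of the primary alcohol to the carbonate, the standard leaving group for iridium allyl chemistry.

Step 9
Reactants: 11 2,4,6-trihydroxybenzaldehyde
Product: 12 2,4-bis(benzyloxy)-6-hydroxybenzaldehyde
Conditions: BnBr (2.1 equiv), K2CO3, DMF, rt
Reagents that add atoms: benzyl bromide, BrCc1ccccc1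
Why: Williamson etherification; the para hydroxyl and one ortho hydroxyl react, and the remaining ortho hydroxyl is held in a hydrogen bond to the formyl group and is the least reactive.

Step 10
Reactants: 12 2,4-bis(benzyloxy)-6-hydroxybenzaldehyde; 10 (E)-3-[3,4-bis(benzyloxy)phenyl]prop-2-en-1-yl methyl carbonate
Product: 13 (R)-2,4-bis(benzyloxy)-6-{[1-(3,4-bis(benzyloxy)phenyl)prop-2-en-1-yl]oxy}benzaldehyde
Conditions: 12, NaH, THF, 0 °C; then 10, [Ir(cod)Cl]2 (2 mol %), (Ra,Rc,Rc)-O,O′-(1,1′-binaphthyl-2,2′-diyl) N,N-bis(1-phenylethyl)phosphoramidite (4 mol %, catalyst pre-activated with n-PrNH2 and freed of amine), THF, rt → 40 °C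
Reagents that add atoms: none
Why: Iridium-catalysed asymmetric allylic etherification: the sodium phenoxide attacks the substituted terminus of the allyliridium intermediate, giving the branched ether, and the ligand fixes the face, which sets the future C2 of L; conversion is stopped early so that the product does not re-ionise.

Step 11
Reactants: 13 (R)-2,4-bis(benzyloxy)-6-{[1-(3,4-bis(benzyloxy)phenyl)prop-2-en-1-yl]oxy}benzaldehyde
Product: 14 (R)-2,4-bis(benzyloxy)-6-{[1-(3,4-bis(benzyloxy)phenyl)prop-2-en-1-yl]oxy}benzoic acid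
Conditions: NaClO2, NaH2PO4, 2-methylbut-2-ene (large excess), t-BuOH–THF–H2O, 0 °C → rt; used at once
Reagents that add atoms: sodium chlorite, [Na+].[O-]Cl=O
Why: Pinnick oxidation of the aldehyde under weakly acidic buffer; the trisubstituted alkene scavenger takes up HOCl faster than the terminal alkene or the alkoxyarenes, and the stereocentre is not involved.

Step 12
Reactants: 14 (R)-2,4-bis(benzyloxy)-6-{[1-(3,4-bis(benzyloxy)phenyl)prop-2-en-1-yl]oxy}benzoic acid; 6 deca-O-benzyl epicatechin-(4β→8)-epicatechin-4β-ol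
Product: 16 dimer-4β-yl (R)-2,4-bis(benzyloxy)-6-{[1-(3,4-bis(benzyloxy)phenyl)prop-2-en-1-yl]oxy}benzoate, via acid chloride 15 (not isolated)
Conditions: 14, 1-chloro-N,N,2-trimethylprop-1-en-1-amine, CH2Cl2, 0 °C → rt; then added to 6, NaN(SiMe3)2 (1.0 equiv), THF, −78 → 0 °C
Reagents that add atoms: none
Why: Acid chloride formation under neutral conditions (no HCl is set free, so the acid-labile allylic benzylic ether is spared), then O-acylation of the sodium alkoxide; the 2,4,6-trialkoxybenzoyl chloride reacts through an acylium-like transition state that tolerates the hindrance on both sides, and the C4–O bond of M is never broken, so its 4β configuration is kept.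

Step 13
Reactants: 16 dimer-4β-yl (R)-2,4-bis(benzyloxy)-6-{[1-(3,4-bis(benzyloxy)phenyl)prop-2-en-1-yl]oxy}benzoate
Product: 17 (2R)-5,7-bis(benzyloxy)-2-[3,4-bis(benzyloxy)phenyl]-4-(dimer-4β-yloxy)-2H-chromene
Conditions: TiCl4, TMEDA (excess), Zn, PbCl2 (cat.), CH3CHBr2, THF–CH2Cl2, 0 → 65 °C; aq. K2CO3 quench; Et3N-deactivated silica
Reagents that add atoms: none
Why: Zinc reduction of the TiCl4–TMEDA complex in the presence of CH3CHBr2 gives a titanium ethylidene, which exchanges with the monosubstituted vinyl group of 16 by [2+2] cycloaddition and cycloreversion, propene leaving. The new alkylidene sits four atoms from the ester carbonyl and adds across C=O to an oxatitanacyclobutane, which collapses to the C3=C4 enol ether and a titanium oxo species. The closest known reaction type is the olefinic-ester cyclisation to cyclic enol ethers with this reduced titanium reagent, a special case of ester carbonyl olefination by titanium alkylidenes. The ring closed is the six-membered pyran ring C of unit L, by intramolecular carbonyl–alkene metathesis, and the former ester alkoxy oxygen ends up exocyclic as the inter-unit ether. No stereocentre is formed, and C2 of L is untouched because neither an allyl–metal nor a cationic intermediate is involved. The step needs chemoselectivity: alkylidene exchange at the vinyl group must outrun direct ethylidenation of the ester, and this is secured because the di-ortho-substituted benzoate of a hindered secondary alcohol is shielded against intermolecular attack, whereas its carbonyl, twisted out of the arene plane, turns a π face toward the ortho-tethered alkylidene. Excess TMEDA keeps the titanium and zinc halides coordinated so that the ionisable benzylic C4–O bond is not exposed to free Lewis acid, and the work-up is basic because 17 is an acid-labile enol ether.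

Step 14
Reactants: 17 (2R)-5,7-bis(benzyloxy)-2-[3,4-bis(benzyloxy)phenyl]-4-(dimer-4β-yloxy)-2H-chromene
Product: 19 (2S,3R,4S)-5,7-bis(benzyloxy)-2-[3,4-bis(benzyloxy)phenyl]-4-(dimer-4β-yloxy)chroman-3-ol, via alkylborane 18 (not isolated)
Conditions: BH3·THF, THF, 0 °C → rt; then NaOH, H2O2, H2O, 0 °C
Reagents that add atoms: hydrogen peroxide, OO
Why: Hydroboration–oxidation of a cyclic enol ether: boron goes to C3 (β to the enol oxygen) and hydrogen to C4 in a syn addition on the face opposite to the C2 aryl group, which sets C4 with its oxygen cis to the aryl group and C3 trans to it; oxidation of the C–B bond proceeds with retention.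

Step 15
Reactants: 19 (2S,3R,4S)-5,7-bis(benzyloxy)-2-[3,4-bis(benzyloxy)phenyl]-4-(dimer-4β-yloxy)chroman-3-ol
Product: 20 (2S,4S)-5,7-bis(benzyloxy)-2-[3,4-bis(benzyloxy)phenyl]-4-(dimer-4β-yloxy)chroman-3-one
Conditions: Dess–Martin periodinane, NaHCO3, CH2Cl2, 0 °C → rt
Reagents that add atoms: none
Why: Buffered periodinane oxidation of the hindered secondary alcohol without acid or base strong enough to enolise; the 2,4-cis ketone, with both substituents quasi-equatorial, is also the more stable epimer.

Step 16
Reactants: 20 (2S,4S)-5,7-bis(benzyloxy)-2-[3,4-bis(benzyloxy)phenyl]-4-(dimer-4β-yloxy)chroman-3-one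
Product: 21 (2S,3S,4S)-5,7-bis(benzyloxy)-2-[3,4-bis(benzyloxy)phenyl]-4-(dimer-4β-yloxy)chroman-3-ol (tetradeca-O-benzyl 22)
Conditions: LiBH(s-Bu)3, THF, −78 °C
Reagents that add atoms: none
Why: Reduction with a bulky hydride, which approaches from the face opposite to both the C2 aryl and the C4 alkoxy group and gives the axial, all-cis alcohol, the same control as in the known conversion of 2,3-trans into 2,3-cis flavan-3-ols.

Step 17
Reactants: 21 (2S,3S,4S)-5,7-bis(benzyloxy)-2-[3,4-bis(benzyloxy)phenyl]-4-(dimer-4β-yloxy)chroman-3-ol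
Product: 22 epicatechin-(4β→8)-epicatechin-(4β→O→4)-(2S,3S,4S)-flavan-3-ol, the target
Conditions: H2 (1 atm), Pd(OH)2/C, THF–MeOH–H2O, rt; filtration and lyophilisation without acid
Reagents that add atoms: none
Why: Catalytic hydrogenolysis of twelve aryl and two alkyl benzyl ethers, each needing only its peripheral phenyl ring on the metal; cleavage of a C4–O bond would need a fully substituted ring A to lie flat on it, the same discrimination that spares the benzylic C2–O1 bonds of flavans in such debenzylations.

## Compound list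

1 | (−)-epicatechin | Oc1cc(O)c2c(c1)O[C@H](c1ccc(O)c(O)c1)[C@H](O)C2 | starting material
2 | 5,7,3′,4′-tetra-O-benzyl-(−)-epicatechin | O(Cc9ccccc9)c1cc(OCc9ccccc9)c2c(c1)O[C@H](c1ccc(OCc9ccccc9)c(OCc9ccccc9)c1)[C@H](O)C2 | intermediate
3 | 3,5,7,3′,4′-penta-O-benzyl-(−)-epicatechin | O(Cc9ccccc9)c1cc(OCc9ccccc9)c2c(c1)O[C@H](c1ccc(OCc9ccccc9)c(OCc9ccccc9)c1)[C@H](OCc9ccccc9)C2 | intermediate
4 | (2R,3R,4S)-4-(2-ethoxyethoxy)-penta-O-benzylepicatechin | O(Cc9ccccc9)c1cc(OCc9ccccc9)c2c(c1)O[C@H](c1ccc(OCc9ccccc9)c(OCc9ccccc9)c1)[C@H](OCc9ccccc9)[C@H]2OCCOCC | intermediate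
5 | deca-O-benzyl epicatechin-(4β→8)-epicatechin | O(Cc9ccccc9)c1cc(OCc9ccccc9)c2c(c1)O[C@H](c1ccc(OCc9ccccc9)c(OCc9ccccc9)c1)[C@H](OCc9ccccc9)[C@H]2c1c(OCc9ccccc9)cc(OCc9ccccc9)c2c1O[C@H](c1ccc(OCc9ccccc9)c(OCc9ccccc9)c1)[C@H](OCc9ccccc9)C2 | intermediate
6 | deca-O-benzyl epicatechin-(4β→8)-epicatechin-4β-ol | O(Cc9ccccc9)c1cc(OCc9ccccc9)c2c(c1)O[C@H](c1ccc(OCc9ccccc9)c(OCc9ccccc9)c1)[C@H](OCc9ccccc9)[C@H]2c1c(OCc9ccccc9)cc(OCc9ccccc9)c2c1O[C@H](c1ccc(OCc9ccccc9)c(OCc9ccccc9)c1)[C@H](OCc9ccccc9)[C@H]2O | intermediate
7 | 3,4-bis(benzyloxy)benzaldehyde | O=Cc1ccc(OCc2ccccc2)c(OCc2ccccc2)c1 | starting material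
8 | ethyl (E)-3-[3,4-bis(benzyloxy)phenyl]prop-2-enoate | CCOC(=O)/C=C/c1ccc(OCc2ccccc2)c(OCc2ccccc2)c1 | intermediate
9 | (E)-3-[3,4-bis(benzyloxy)phenyl]prop-2-en-1-ol | OC/C=C/c1ccc(OCc2ccccc2)c(OCc2ccccc2)c1 | intermediate
10 | (E)-3-[3,4-bis(benzyloxy)phenyl]prop-2-en-1-yl methyl carbonate | COC(=O)OC/C=C/c1ccc(OCc2ccccc2)c(OCc2ccccc2)c1 | intermediate
11 | 2,4,6-trihydroxybenzaldehyde | O=Cc1c(O)cc(O)cc1O | starting material
12 | 2,4-bis(benzyloxy)-6-hydroxybenzaldehyde | O=Cc1c(O)cc(OCc2ccccc2)cc1OCc1ccccc1 | intermediate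
13 | (R)-2,4-bis(benzyloxy)-6-{[1-(3,4-bis(benzyloxy)phenyl)prop-2-en-1-yl]oxy}benzaldehyde | O=Cc1c(OCc9ccccc9)cc(OCc9ccccc9)cc1O[C@@H](c1ccc(OCc9ccccc9)c(OCc9ccccc9)c1)C=C | intermediate
14 | (R)-2,4-bis(benzyloxy)-6-{[1-(3,4-bis(benzyloxy)phenyl)prop-2-en-1-yl]oxy}benzoic acid | OC(=O)c1c(OCc9ccccc9)cc(OCc9ccccc9)cc1O[C@@H](c1ccc(OCc9ccccc9)c(OCc9ccccc9)c1)C=C | intermediate
15 | (R)-2,4-bis(benzyloxy)-6-{[1-(3,4-bis(benzyloxy)phenyl)prop-2-en-1-yl]oxy}benzoyl chloride | ClC(=O)c1c(OCc9ccccc9)cc(OCc9ccccc9)cc1O[C@@H](c1ccc(OCc9ccccc9)c(OCc9ccccc9)c1)C=C | intermediate (not isolated)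
16 | dimer-4β-yl (R)-2,4-bis(benzyloxy)-6-{[1-(3,4-bis(benzyloxy)phenyl)prop-2-en-1-yl]oxy}benzoate | O(Cc9ccccc9)c1cc(OCc9ccccc9)c2c(c1)O[C@H](c1ccc(OCc9ccccc9)c(OCc9ccccc9)c1)[C@H](OCc9ccccc9)[C@H]2c1c(OCc9ccccc9)cc(OCc9ccccc9)c2c1O[C@H](c1ccc(OCc9ccccc9)c(OCc9ccccc9)c1)[C@H](OCc9ccccc9)[C@H]2OC(=O)c1c(OCc9ccccc9)cc(OCc9ccccc9)cc1O[C@@H](c1ccc(OCc9ccccc9)c(OCc9ccccc9)c1)C=C | intermediate
17 | (2R)-5,7-bis(benzyloxy)-2-[3,4-bis(benzyloxy)phenyl]-4-(dimer-4β-yloxy)-2H-chromene | O(Cc9ccccc9)c1cc(OCc9ccccc9)c2c(c1)O[C@H](c1ccc(OCc9ccccc9)c(OCc9ccccc9)c1)[C@H](OCc9ccccc9)[C@H]2c1c(OCc9ccccc9)cc(OCc9ccccc9)c2c1O[C@H](c1ccc(OCc9ccccc9)c(OCc9ccccc9)c1)[C@H](OCc9ccccc9)[C@H]2OC1=C[C@H](c4ccc(OCc9ccccc9)c(OCc9ccccc9)c4)Oc3cc(OCc9ccccc9)cc(OCc9ccccc9)c13 | intermediate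
18 | C3 alkylborane of unit L (BH2 trans to the C2 aryl group, C4 oxygen cis to it) | O(Cc9ccccc9)c1cc(OCc9ccccc9)c2c(c1)O[C@H](c1ccc(OCc9ccccc9)c(OCc9ccccc9)c1)[C@H](OCc9ccccc9)[C@H]2c1c(OCc9ccccc9)cc(OCc9ccccc9)c2c1O[C@H](c1ccc(OCc9ccccc9)c(OCc9ccccc9)c1)[C@H](OCc9ccccc9)[C@H]2O[C@H]1c2c(OCc9ccccc9)cc(OCc9ccccc9)cc2O[C@@H](c2ccc(OCc9ccccc9)c(OCc9ccccc9)c2)[C@@H]1B | intermediate (not isolated)
19 | (2S,3R,4S)-5,7-bis(benzyloxy)-2-[3,4-bis(benzyloxy)phenyl]-4-(dimer-4β-yloxy)chroman-3-ol (2,3-trans, 3,4-trans) | O(Cc9ccccc9)c1cc(OCc9ccccc9)c2c(c1)O[C@H](c1ccc(OCc9ccccc9)c(OCc9ccccc9)c1)[C@H](OCc9ccccc9)[C@H]2c1c(OCc9ccccc9)cc(OCc9ccccc9)c2c1O[C@H](c1ccc(OCc9ccccc9)c(OCc9ccccc9)c1)[C@H](OCc9ccccc9)[C@H]2O[C@H]1c2c(OCc9ccccc9)cc(OCc9ccccc9)cc2O[C@@H](c2ccc(OCc9ccccc9)c(OCc9ccccc9)c2)[C@@H]1O | intermediate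
20 | (2S,4S)-5,7-bis(benzyloxy)-2-[3,4-bis(benzyloxy)phenyl]-4-(dimer-4β-yloxy)chroman-3-one | O(Cc9ccccc9)c1cc(OCc9ccccc9)c2c(c1)O[C@H](c1ccc(OCc9ccccc9)c(OCc9ccccc9)c1)[C@H](OCc9ccccc9)[C@H]2c1c(OCc9ccccc9)cc(OCc9ccccc9)c2c1O[C@H](c1ccc(OCc9ccccc9)c(OCc9ccccc9)c1)[C@H](OCc9ccccc9)[C@H]2O[C@H]1c2c(OCc9ccccc9)cc(OCc9ccccc9)cc2O[C@@H](c2ccc(OCc9ccccc9)c(OCc9ccccc9)c2)C1=O | intermediate
21 | (2S,3S,4S)-5,7-bis(benzyloxy)-2-[3,4-bis(benzyloxy)phenyl]-4-(dimer-4β-yloxy)chroman-3-ol (all-cis; tetradeca-O-benzyl 22) | O(Cc9ccccc9)c1cc(OCc9ccccc9)c2c(c1)O[C@H](c1ccc(OCc9ccccc9)c(OCc9ccccc9)c1)[C@H](OCc9ccccc9)[C@H]2c1c(OCc9ccccc9)cc(OCc9ccccc9)c2c1O[C@H](c1ccc(OCc9ccccc9)c(OCc9ccccc9)c1)[C@H](OCc9ccccc9)[C@H]2O[C@H]1c2c(OCc9ccccc9)cc(OCc9ccccc9)cc2O[C@@H](c2ccc(OCc9ccccc9)c(OCc9ccccc9)c2)[C@H]1O | intermediate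
22 | CNP0310719.1: epicatechin-(4β→8)-epicatechin-(4β→O→4)-(2S,3S,4S)-flavan-3-ol | Oc1cc(O)c2c(c1)O[C@H](c1ccc(O)c(O)c1)[C@H](O)[C@H]2c1c(O)cc(O)c2c1O[C@H](c1ccc(O)c(O)c1)[C@H](O)[C@H]2O[C@H]1c2c(O)cc(O)cc2O[C@@H](c2ccc(O)c(O)c2)[C@H]1O | target

## Step count and least certain steps

Total: 17 steps. Longest linear sequence: 11 steps (1 → 22 through steps 1–5 and 12–17; the branch from 7 through steps 6–8, 10, 11 and 12–17 is equally long).

**Step 13 (key step).**
- What may go wrong: direct ethylidenation of the ester in place of alkylidene exchange, which stops at an open-chain enol ether; no reaction at the shielded carbonyl; ionisation of the benzylic C4(M)–O bond by residual titanium or zinc Lewis acid; loss of the aryloxy group from the titanium alkylidene next to the allylic ether.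
- Fallback: two separate operations without Lewis acid, setting out from 16. Methylenation of the ester carbonyl with Cp2TiMe2 (toluene–THF, 65 °C) gives the 1-(dimer-4β-yloxy)vinyl arene F1. Ring-closing metathesis of F1 with the second-generation Grubbs catalyst (H2IMes)(PCy3)Cl2Ru=CHPh (toluene, 70 °C) then initiates at the monosubstituted alkene, closes onto the enol ether and releases ethene. The route is rejoined at 17.

**Step 12.**
- What may go wrong: slow acylation because alkoxide and acyl chloride are both hindered; self-protonation of the allylic benzylic ether of 14 on standing, or its loss during activation.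
- Fallback: the free acid is avoided altogether, setting out from 6. 2,4,6-Trihydroxybenzoic acid F2 is condensed with acetone (trifluoroacetic acid, trifluoroacetic anhydride) to 5,7-dihydroxy-2,2-dimethyl-4H-1,3-benzodioxin-4-one F3, which is benzylated (BnBr, K2CO3, DMF, 60 °C) to 5,7-bis(benzyloxy)-2,2-dimethyl-4H-1,3-benzodioxin-4-one F4. The sodium alkoxide of 6 (NaH, THF, 0 °C → rt) opens F4 with loss of acetone to dimer-4β-yl 2,4-bis(benzyloxy)-6-hydroxybenzoate F5. The iridium etherification of step 10 is then run on the sodium phenoxide of F5 with carbonate 10, under ligand control, and the route is rejoined at 16.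

**Step 14.**
- What may go wrong: poor facial discrimination, since the C2 aryl group must outweigh the large chiral alkoxy group at C4; slow addition to the hindered trisubstituted enol ether; fragmentation of the β-oxygenated borane with opening of the pyran ring.
- Fallback: an oxidation–reduction pair that contains no boron, setting out from 17. Dimethyldioxirane (acetone–CH2Cl2, −78 → 0 °C) epoxidises the enol ether on the face opposite to the aryl group to the 3,4-epoxide F6, which is not isolated. i-Bu2AlH (CH2Cl2, −78 °C) opens it at the acetal carbon C4 and delivers hydride from the aluminate on the face of the C3 oxygen. The route is rejoined at 19.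

**Step 17.**
- What may go wrong: hydrogenolysis of the C4–O bonds of the central ether while the two slower alkyl benzyl ethers are being cleaved; solvolysis of the ether by acidic catalyst residues once the ring A phenols are free.
- Fallback: debenzylation by electron transfer in place of surface catalysis, setting out from 21. Lithium 4,4′-di-tert-butylbiphenylide (THF, −78 °C; neutral NH4Cl quench under argon) cleaves O–CH2Ph bonds through the radical anion of the unsubstituted phenyl ring. The alkoxy-substituted rings, and then their phenoxides, are far poorer electron acceptors, which is what should protect the C4–O and C2–O1 bonds. No new compound is made on this way (F0), and the route is rejoined at 22.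

**Step 10.**
- What may go wrong: erosion of enantiomeric purity and drift to the linear cinnamyl ether by re-ionisation of the product, since the phenoxide of 12 is a fairly good leaving group and the aryl group stabilises the allyl cation; sluggish attack of a chelated, ortho-substituted phenoxide.
- Fallback: resolution in place of asymmetric induction, setting out from 12 and 10. The etherification is run with an achiral ligand ([Ir(cod)Cl]2, P(OPh)3, THF, rt) to the racemic branched ether, and 13 is separated from its enantiomer, (S)-2,4-bis(benzyloxy)-6-{[1-(3,4-bis(benzyloxy)phenyl)prop-2-en-1-yl]oxy}benzaldehyde F7, by preparative chromatography on a chiral stationary phase. The route is rejoined at 13.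

**Step 5.**
- What may go wrong: further oxidation of the new benzylic alcohol to the C4 ketone; competing hydride abstraction at the doubly benzylic C4–H of U.
- Fallback: the C4 oxygen of M is introduced before the dimer is made and carried as a latent thioether, setting out from 4. Exchange with 2,6-dimethylbenzenethiol (BF3·OEt2, CH2Cl2, −78 °C) gives (2R,3S,4S)-4-(2,6-dimethylphenylthio)-penta-O-benzylepicatechin F8, which is inert to hard Lewis acids. F8 (excess) is then coupled through its C8 with 4 as in step 4 (TMSOTf cat., CH2Cl2, −78 °C) to deca-O-benzyl epicatechin-(4β→8)-epicatechin 4β-(2,6-dimethylphenyl) thioether F9. Thiophilic activation of F9 in the presence of water (N-iodosuccinimide, H2O, CH2Cl2–MeCN, −20 °C) gives the 4β-alcohol, water adding anti to the C3 benzyloxy group. The route is rejoined at 6.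

## Further compounds

F1 | step 13 | 1-(dimer-4β-yloxy)vinyl arene: 16 with C=CH2 in place of C=O | O(Cc9ccccc9)c1cc(OCc9ccccc9)c2c(c1)O[C@H](c1ccc(OCc9ccccc9)c(OCc9ccccc9)c1)[C@H](OCc9ccccc9)[C@H]2c1c(OCc9ccccc9)cc(OCc9ccccc9)c2c1O[C@H](c1ccc(OCc9ccccc9)c(OCc9ccccc9)c1)[C@H](OCc9ccccc9)[C@H]2OC(=C)c1c(OCc9ccccc9)cc(OCc9ccccc9)cc1O[C@@H](c1ccc(OCc9ccccc9)c(OCc9ccccc9)c1)C=C
F2 | step 12 | 2,4,6-trihydroxybenzoic acid | OC(=O)c1c(O)cc(O)cc1O
F3 | step 12 | 5,7-dihydroxy-2,2-dimethyl-4H-1,3-benzodioxin-4-one | CC1(C)OC(=O)c2c(O)cc(O)cc2O1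
F4 | step 12 | 5,7-bis(benzyloxy)-2,2-dimethyl-4H-1,3-benzodioxin-4-one | CC1(C)OC(=O)c2c(OCc9ccccc9)cc(OCc9ccccc9)cc2O1
F5 | step 12 | dimer-4β-yl 2,4-bis(benzyloxy)-6-hydroxybenzoate | O(Cc9ccccc9)c1cc(OCc9ccccc9)c2c(c1)O[C@H](c1ccc(OCc9ccccc9)c(OCc9ccccc9)c1)[C@H](OCc9ccccc9)[C@H]2c1c(OCc9ccccc9)cc(OCc9ccccc9)c2c1O[C@H](c1ccc(OCc9ccccc9)c(OCc9ccccc9)c1)[C@H](OCc9ccccc9)[C@H]2OC(=O)c1c(OCc9ccccc9)cc(OCc9ccccc9)cc1O
F6 | step 14 | 3,4-epoxide of 17, epoxide oxygen trans to the C2 aryl group | O(Cc9ccccc9)c1cc(OCc9ccccc9)c2c(c1)O[C@H](c1ccc(OCc9ccccc9)c(OCc9ccccc9)c1)[C@H](OCc9ccccc9)[C@H]2c1c(OCc9ccccc9)cc(OCc9ccccc9)c2c1O[C@H](c1ccc(OCc9ccccc9)c(OCc9ccccc9)c1)[C@H](OCc9ccccc9)[C@H]2O[C@@]14c2c(OCc9ccccc9)cc(OCc9ccccc9)cc2O[C@@H](c2ccc(OCc9ccccc9)c(OCc9ccccc9)c2)[C@@H]1O4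
F0 | step 17 | none | none
F7 | step 10 | (S)-2,4-bis(benzyloxy)-6-{[1-(3,4-bis(benzyloxy)phenyl)prop-2-en-1-yl]oxy}benzaldehyde | O=Cc1c(OCc9ccccc9)cc(OCc9ccccc9)cc1O[C@H](c1ccc(OCc9ccccc9)c(OCc9ccccc9)c1)C=C
F8 | step 5 | (2R,3S,4S)-4-(2,6-dimethylphenylthio)-penta-O-benzylepicatechin | O(Cc9ccccc9)c1cc(OCc9ccccc9)c2c(c1)O[C@H](c1ccc(OCc9ccccc9)c(OCc9ccccc9)c1)[C@H](OCc9ccccc9)[C@H]2Sc1c(C)cccc1C
F9 | step 5 | deca-O-benzyl epicatechin-(4β→8)-epicatechin 4β-(2,6-dimethylphenyl) thioether | O(Cc9ccccc9)c1cc(OCc9ccccc9)c2c(c1)O[C@H](c1ccc(OCc9ccccc9)c(OCc9ccccc9)c1)[C@H](OCc9ccccc9)[C@H]2c1c(OCc9ccccc9)cc(OCc9ccccc9)c2c1O[C@H](c1ccc(OCc9ccccc9)c(OCc9ccccc9)c1)[C@H](OCc9ccccc9)[C@H]2Sc1c(C)cccc1C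
A1 | alternative 1 | phenol with unit U at C8, open pyran chain at C4a, silyl ether at C5 and free hydroxyl at C8a | O(Cc9ccccc9)c1cc(OCc9ccccc9)c2c(c1)O[C@H](c1ccc(OCc9ccccc9)c(OCc9ccccc9)c1)[C@H](OCc9ccccc9)[C@H]2c1c(OCc9ccccc9)cc(O[Si](C(C)C)(C(C)C)C(C)C)c(C[C@@H](OCc9ccccc9)[C@@H](O[Si](C)(C)C(C)(C)C)c3ccc(OCc9ccccc9)c(OCc9ccccc9)c3)c1O
A2 | alternative 1 | 3-benzyloxy-4-(penta-O-benzylepicatechin-4β-yl)cyclobut-2-en-1-one | O(Cc9ccccc9)c1cc(OCc9ccccc9)c2c(c1)O[C@H](c1ccc(OCc9ccccc9)c(OCc9ccccc9)c1)[C@H](OCc9ccccc9)[C@H]2C1C(=O)C=C1OCc9ccccc9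
A3 | alternative 1 | triisopropylsilyl ynol ether carrying the C4–C3–C2 chain of M (C3 benzyl ether, C2 tert-butyldimethylsilyl ether) | CC(C)[Si](C(C)C)(C(C)C)OC#CC[C@@H](OCc9ccccc9)[C@@H](O[Si](C)(C)C(C)(C)C)c1ccc(OCc9ccccc9)c(OCc9ccccc9)c1
A4 | alternative 2 | 3-benzyloxy-5,7-bis(benzyloxy)-4-(penta-O-benzylepicatechin-8-yl)chroman-2-ol, 3,4-trans, lactol anomers | O(Cc9ccccc9)c1cc(OCc9ccccc9)c2c(c1)OC(O)[C@H](OCc9ccccc9)[C@H]2c1c(OCc9ccccc9)cc(OCc9ccccc9)c2c1O[C@H](c1ccc(OCc9ccccc9)c(OCc9ccccc9)c1)[C@H](OCc9ccccc9)C2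
A5 | alternative 2 | [2,4-bis(benzyloxy)-6-hydroxyphenyl](penta-O-benzylepicatechin-8-yl)methanol | Oc1cc(OCc9ccccc9)cc(OCc9ccccc9)c1C(O)c1c(OCc9ccccc9)cc(OCc9ccccc9)c2c1O[C@H](c1ccc(OCc9ccccc9)c(OCc9ccccc9)c1)[C@H](OCc9ccccc9)C2
A6 | alternative 2 | 1-[2-(benzyloxy)ethenyl]pyrrolidine | C(=COCc1ccccc1)N1CCCC1
A7 | alternative 3 | nona-O-benzyl epicatechin-(4β→8)-(2,3-cis-flavan-3,4-diol), C4 epimers of M | O(Cc9ccccc9)c1cc(OCc9ccccc9)c2c(c1)O[C@H](c1ccc(OCc9ccccc9)c(OCc9ccccc9)c1)[C@H](OCc9ccccc9)[C@H]2c1c(OCc9ccccc9)cc(OCc9ccccc9)c2c1O[C@H](c1ccc(OCc9ccccc9)c(OCc9ccccc9)c1)[C@H](O)C2O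
A8 | alternative 3 | 4β-[2,4-bis(benzyloxy)-6-hydroxyphenyl]-penta-O-benzylepicatechin | O(Cc9ccccc9)c1cc(OCc9ccccc9)c2c(c1)O[C@H](c1ccc(OCc9ccccc9)c(OCc9ccccc9)c1)[C@H](OCc9ccccc9)[C@H]2c1c(OCc9ccccc9)cc(OCc9ccccc9)cc1O
A9 | alternative 3 | cis-3-[3,4-bis(benzyloxy)phenyl]oxirane-2-carbaldehyde | O=C[C@H]1O[C@H]1c1ccc(OCc9ccccc9)c(OCc9ccccc9)c1
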